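**Retrosynthetic overview** (ring A = benzo ring of the chromone, ring C = pyranone, ring B = pendant aryl, ring D = dihydrofuran)
1. Target ⇒ 2'-iodoisoflavone + (R)-2-(oxiran-2-yl)propan-2-ol: ring D is cut at aryl C–CH2 and aryl C–O (Pd/norbornene annulation); the stereocenter arrives ready-made in the epoxide and is retained.
2. 2'-Iodoisoflavone ⇒ 2,4,6-trihydroxyphenyl 2-iodo-4,5-dimethoxybenzyl ketone + one carbon from DMF-DMA: ring C is cut at O1–C2 and C2–C3.
3. Forward, both closures run in one flask, ring C first and ring D second; rings A and B are bought.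
4. Ketone ⇒ phloroglucinol + 2-iodo-4,5-dimethoxyphenylacetonitrile (Houben–Hoesch); the nitrile ⇒ homoveratronitrile + N-iodosuccinimide.
5. Epoxide ⇒ methyl (R)-glycidate + 2 MeMgCl.

Assumption: the purchased methyl (R)-glycidate has ≥98% ee; the ee of the target rests on it, because no later step breaks a bond at the stereocenter.

**Route**

Step 1
Reactants: 1 2-(3,4-dimethoxyphenyl)acetonitrile
Product: 2 2-(2-iodo-4,5-dimethoxyphenyl)acetonitrile
Conditions: NIS (1.05 equiv), TFA (0.3 equiv), MeCN, 20 °C, 4 h
Reagents that add atoms: N-iodosuccinimide, O=C1CCC(=O)N1I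
Why: Electrophilic aromatic iodination (SEAr) with TFA-activated NIS goes to C6 of the veratrole ring, para to the 3-methoxy group and the least hindered activated site, and no stereocenter is formed.

Step 2
Reactants: 2 2-(2-iodo-4,5-dimethoxyphenyl)acetonitrile, 3 benzene-1,3,5-triol (phloroglucinol)
Product: 5 2-(2-iodo-4,5-dimethoxyphenyl)-1-(2,4,6-trihydroxyphenyl)ethan-1-one, via ketiminium chloride 4 (not isolated)
Conditions: ZnCl2 (0.3 equiv), HCl gas, Et2O, 0 °C, 24 h; then H2O, 100 °C, 2 h
Reagents that add atoms: water, O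
Why: Houben–Hoesch reaction, in which the HCl/ZnCl2-activated nitrile C-acylates the symmetric, highly nucleophilic phloroglucinol once at 0 °C (the ketiminium salt deactivates the ring and the aryl iodide is untouched) and hot water hydrolyses the ketiminium chloride to the ketone.

Step 3
Reactants: 6 methyl (2R)-oxirane-2-carboxylate
Product: 8 2-[(2R)-oxiran-2-yl]propan-2-ol, via epoxy ketone 7 (not isolated)
Conditions: MeMgCl (2.2 equiv), THF, −78 to −40 °C, 1 h; sat. aq. NH4Cl at −40 °C; Et2O extraction, cold concentration, bulb-to-bulb distillation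
Reagents that add atoms: methylmagnesium chloride, C[Mg]Cl
Why: Double Grignard addition to the chelation-activated ester is much faster at low temperature than opening of the epoxide, and no bond at the stereocenter is broken, so the (R) configuration of 6 is carried unchanged into 8.

Step 4
Reactants: 5 2-(2-iodo-4,5-dimethoxyphenyl)-1-(2,4,6-trihydroxyphenyl)ethan-1-one, 8 2-[(2R)-oxiran-2-yl]propan-2-ol
Product: 11 5,7-dihydroxy-3-[(2R)-2-(2-hydroxypropan-2-yl)-4,5-dimethoxy-2,3-dihydro-1-benzofuran-7-yl]-4H-chromen-4-one, via enaminone 9 (not isolated), via 2'-iodoisoflavone 10 (not isolated)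
Conditions: DMF-DMA (2 equiv), THF, 60 °C, 3 h; volatiles removed in vacuo; then 8 (3 equiv), Pd(OAc)2 (10 mol %), RuPhos (2-dicyclohexylphosphino-2',6'-diisopropoxybiphenyl, 20 mol %), isopropyl bicyclo[2.2.1]hept-5-ene-2-carboxylate (1 equiv), KOAc (2.5 equiv), DMF, 100 °C, sealed tube, 16 h; aq. NH4Cl work-up
Reagents that add atoms: N,N-dimethylformamide dimethyl acetal, CN(C)C(OC)OC
Why: Proposed new method: a one-flask merger of two known reaction types, the DMF-DMA ring closure of 2-hydroxydeoxybenzoins to isoflavones (enaminone formation at the activated CH2, then addition–elimination by the chelated 2-OH closes ring C) and the Catellani-type Pd/norbornene annulation of ortho-substituted aryl iodides with epoxides (zerovalent palladium inserts into C2'–I, norbornene insertion and palladation of the only free ortho C3'–H give the aryl–norbornyl palladacycle, which opens 8 at its CH2 terminus, C–C reductive elimination and norbornene extrusion leave a divalent aryl palladium alkoxide whose C–O reductive elimination closes ring D), with the C1' chromonyl group enforcing mono-alkylation and the mild base KOAc limiting phenoxide side reactions; the stereocenter is not created here but carried over from 8 with retention, because only the CH2–O bond of the epoxide is broken.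

**Compound list**

1 | 2-(3,4-dimethoxyphenyl)acetonitrile | N#CCc1ccc(OC)c(OC)c1 | starting material
2 | 2-(2-iodo-4,5-dimethoxyphenyl)acetonitrile | N#CCc1cc(OC)c(OC)cc1I | intermediate
3 | benzene-1,3,5-triol (phloroglucinol, anhydrous) | Oc1cc(O)cc(O)c1 | starting material
4 | 2-(2-iodo-4,5-dimethoxyphenyl)-1-(2,4,6-trihydroxyphenyl)ethan-1-iminium chloride | [Cl-].[NH2+]=C(Cc1cc(OC)c(OC)cc1I)c1c(O)cc(O)cc1O | intermediate
5 | 2-(2-iodo-4,5-dimethoxyphenyl)-1-(2,4,6-trihydroxyphenyl)ethan-1-one | O=C(Cc1cc(OC)c(OC)cc1I)c1c(O)cc(O)cc1O | intermediate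
6 | methyl (2R)-oxirane-2-carboxylate (methyl (R)-glycidate) | COC(=O)[C@H]1CO1 | starting material
7 | 1-[(2R)-oxiran-2-yl]ethan-1-one | CC(=O)[C@H]1CO1 | intermediate
8 | 2-[(2R)-oxiran-2-yl]propan-2-ol | CC(C)(O)[C@H]1CO1 | intermediate
9 | 3-(dimethylamino)-2-(2-iodo-4,5-dimethoxyphenyl)-1-(2,4,6-trihydroxyphenyl)prop-2-en-1-one (E/Z not defined) | CN(C)C=C(C(=O)c1c(O)cc(O)cc1O)c1cc(OC)c(OC)cc1I | intermediate
10 | 5,7-dihydroxy-3-(2-iodo-4,5-dimethoxyphenyl)-4H-chromen-4-one | O=c1c(-c2cc(OC)c(OC)cc2I)coc2cc(O)cc(O)c12 | intermediate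
11 | 5,7-dihydroxy-3-[(2R)-2-(2-hydroxypropan-2-yl)-4,5-dimethoxy-2,3-dihydro-1-benzofuran-7-yl]-4H-chromen-4-one | COc1cc(-c2coc3cc(O)cc(O)c3c2=O)c2c(c1OC)C[C@H](C(C)(C)O)O2 | target

**Totals**

Total step count: 4. Longest linear sequence: 3 (steps 1, 2 and 4); step 3 is a one-step side branch.

**Steps most likely to fail, with fallbacks**

First, step 4. The risks are:
- the C3'–H to be palladated is flanked by the iodide and a methoxy group;
- the acidic 7-OH can be alkylated by 8;
- the chromone C2–H can intercept the aryl palladium species;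
- DMF-DMA can O-methylate the phloroglucinol unit.

The fallback gives up the one-flask double closure for a stepwise, protected sequence; it sets out from 5 and comes back to the route at 11. Ketone 5 is closed with DMF-DMA as before, but 10 is isolated by precipitation from dilute aqueous acid. Its acidic 7-OH is capped with MOMCl (1.1 equiv) and K2CO3 in acetone at 20 °C, the chelated 5-OH staying free, to give 5-hydroxy-3-(2-iodo-4,5-dimethoxyphenyl)-7-(methoxymethoxy)-4H-chromen-4-one F1. The Pd/norbornene annulation with 8 under the palladium conditions of step 4 then gives 5-hydroxy-3-[(2R)-2-(2-hydroxypropan-2-yl)-4,5-dimethoxy-2,3-dihydro-1-benzofuran-7-yl]-7-(methoxymethoxy)-4H-chromen-4-one F2. Finally, 2 M HCl in MeOH at 40 °C removes the acetal and gives 11.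

Second, step 3. The risks are chloride or Grignard opening of the epoxide, Payne rearrangement of the magnesium alkoxide, and loss of the small, water-soluble product on isolation. The fallback masks the epoxide as a chlorohydrin during the Grignard step; it sets out from 6 and comes back at 8. HCl (2 M in Et2O, 0 °C) opens 6 at its CH2 terminus to methyl (2S)-3-chloro-2-hydroxypropanoate F3; the descriptor changes only because CH2Cl outranks the ester carbon. MeMgCl (3.3 equiv, THF, −40 to 0 °C) converts F3 into (2S)-1-chloro-3-methylbutane-2,3-diol F4. Powdered NaOH in Et2O at 20 °C then closes the secondary alkoxide onto CH2Cl, giving 8 with the C–O bond at the stereocenter untouched throughout.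

Third, step 2. The risks are an oily, incompletely formed ketiminium salt and poor conversion of the ortho-iodo nitrile under Hoesch conditions. The fallback replaces nitrile addition by Friedel–Crafts C-acylation with the carboxylic acid; it sets out from 2 and comes back at 5. Nitrile 2 is hydrolysed (NaOH, EtOH/H2O, reflux; then HCl) to 2-(2-iodo-4,5-dimethoxyphenyl)acetic acid F5. F5 is heated with 3 in BF3·OEt2 as solvent at 80 °C for 90 min, and aqueous NaOAc work-up gives 5.

Further compounds
F1 | step 4 | 5-hydroxy-3-(2-iodo-4,5-dimethoxyphenyl)-7-(methoxymethoxy)-4H-chromen-4-one | O=c1c(-c2cc(OC)c(OC)cc2I)coc2cc(OCOC)cc(O)c12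
F2 | step 4 | 5-hydroxy-3-[(2R)-2-(2-hydroxypropan-2-yl)-4,5-dimethoxy-2,3-dihydro-1-benzofuran-7-yl]-7-(methoxymethoxy)-4H-chromen-4-one | COc1cc(-c2coc3cc(OCOC)cc(O)c3c2=O)c2c(c1OC)C[C@H](C(C)(C)O)O2
F3 | step 3 | methyl (2S)-3-chloro-2-hydroxypropanoate | COC(=O)[C@H](O)CCl
F4 | step 3 | (2S)-1-chloro-3-methylbutane-2,3-diol | CC(C)(O)[C@H](O)CCl
F5 | step 2 | 2-(2-iodo-4,5-dimethoxyphenyl)acetic acid | OC(=O)Cc1cc(OC)c(OC)cc1I
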